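**Strategy**

The 1,4-dioxane ring is opened at its only C–C single bond between sp3 carbons, C2–C3 of the benzodioxine (CH(CH2OH)–CH(aryl)). This leaves a catechol diether of methyl 5-hydroxyferulate: a 2-oxoethyl ether on O1 and an electron-rich benzyl ether on O4. The key step exploits two features: C3 is a benzylic ether carbon para to an oxygen of the pendant aryl ring, so DDQ removes hydride from it, and C2 is alpha to the hydroxymethyl carbon, held as an aldehyde. In one flask, DDQ oxidation, chiral enamine formation and cyclisation forge C2–C3, close the dioxane ring and set both stereocentres; borohydride then delivers the hydroxymethyl group.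

Key step: step 7

Remark: the SMILES is read as the trans (2R,3R) isomer (aryl on C3 and CH2OH on C2 on opposite ring faces). Benzodioxine numbering is O1, C2 (CH2OH), C3 (aryl), O4, C6 (propenal), C8 (OMe).

**Route**

Step 1
Reactants: 1 methyl 3,4-dihydroxy-5-methoxybenzoate
Product: 2 methyl 7-methoxy-2,2-dimethyl-1,3-benzodioxole-5-carboxylate
Conditions: 2,2-dimethoxypropane, p-TsOH (cat.), toluene, reflux, Soxhlet with 4 Å MS
Reagents that add atoms: 2,2-dimethoxypropane, COC(C)(C)OC
Why: Acid-catalysed transketalisation of the catechol, driven by removal of methanol, should give the five-membered isopropylidene ketal while the ester stays inert.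

Step 2
Reactants: 2 methyl 7-methoxy-2,2-dimethyl-1,3-benzodioxole-5-carboxylate
Product: 3 (7-methoxy-2,2-dimethyl-1,3-benzodioxol-5-yl)methanol
Conditions: LiAlH4, THF, 0 °C
Reagents that add atoms: none
Why: LiAlH4 reduction of the aryl ester should give the benzyl alcohol, the ketal and the aryl ethers being inert to hydride.

Step 3
Reactants: 4 3,4-dihydroxy-5-methoxybenzaldehyde (5-hydroxyvanillin)
Product: 5 2-(4-formyl-2-hydroxy-6-methoxyphenoxy)-N-methoxy-N-methylacetamide
Conditions: 2-chloro-N-methoxy-N-methylacetamide (1.05 equiv), Li2CO3 (1.1 equiv), NaI (cat.), DMF, 50 °C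
Reagents that add atoms: 2-chloro-N-methoxy-N-methylacetamide, CON(C)C(=O)CCl
Why: Williamson alkylation under weak-base control should be selective for O4, because only the 4-OH (para to the formyl group, the more acidic phenol) is deprotonated by Li2CO3 and the alpha-halo amide is activated by iodide exchange.

Step 4
Reactants: 5 2-(4-formyl-2-hydroxy-6-methoxyphenoxy)-N-methoxy-N-methylacetamide; 3 (7-methoxy-2,2-dimethyl-1,3-benzodioxol-5-yl)methanol
Product: 6 2-[4-formyl-2-methoxy-6-[(7-methoxy-2,2-dimethyl-1,3-benzodioxol-5-yl)methoxy]phenoxy]-N-methoxy-N-methylacetamide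
Conditions: PPh3, DIAD, THF, 0 °C to rt
Reagents that add atoms: none
Why: Mitsunobu etherification of the remaining phenol with the primary benzylic alcohol should give the benzyl aryl ether, with aldehyde, Weinreb amide and ketal untouched under these neutral conditions.

Step 5
Reactants: 6 2-[4-formyl-2-methoxy-6-[(7-methoxy-2,2-dimethyl-1,3-benzodioxol-5-yl)methoxy]phenoxy]-N-methoxy-N-methylacetamide
Product: 7 methyl (E)-3-[3-methoxy-4-[2-[methoxy(methyl)amino]-2-oxoethoxy]-5-[(7-methoxy-2,2-dimethyl-1,3-benzodioxol-5-yl)methoxy]phenyl]prop-2-enoate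
Conditions: methyl (triphenylphosphoranylidene)acetate, toluene, 80 °C
Reagents that add atoms: methyl (triphenylphosphoranylidene)acetate, COC(=O)C=P(c1ccccc1)(c1ccccc1)c1ccccc1
Why: Wittig olefination of the aryl aldehyde with a stabilised ylide should give the E-cinnamate, the Weinreb amide being unreactive towards the ylide.

Step 6
Reactants: 7 methyl (E)-3-[3-methoxy-4-[2-[methoxy(methyl)amino]-2-oxoethoxy]-5-[(7-methoxy-2,2-dimethyl-1,3-benzodioxol-5-yl)methoxy]phenyl]prop-2-enoate
Product: 8 methyl (E)-3-[3-methoxy-5-[(7-methoxy-2,2-dimethyl-1,3-benzodioxol-5-yl)methoxy]-4-(2-oxoethoxy)phenyl]prop-2-enoate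
Conditions: DIBAL-H (1.1 equiv), THF, −78 °C; aq. Rochelle salt; used without storage
Reagents that add atoms: none
Why: Partial reduction of the Weinreb amide through its chelated tetrahedral aluminium adduct should stop at the aldehyde, since in THF at −78 °C the activated alpha-aryloxy amide reacts much faster than the conjugated, electron-rich methyl cinnamate.

Step 7
Reactants: 8 methyl (E)-3-[3-methoxy-5-[(7-methoxy-2,2-dimethyl-1,3-benzodioxol-5-yl)methoxy]-4-(2-oxoethoxy)phenyl]prop-2-enoate
Product: 11 methyl (E)-3-[(2R,3R)-2-(hydroxymethyl)-8-methoxy-3-(7-methoxy-2,2-dimethyl-1,3-benzodioxol-5-yl)-2,3-dihydro-1,4-benzodioxin-6-yl]prop-2-enoate, via oxocarbenium ion 9 (not isolated), via trans-aldehyde 10 (not isolated)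
Conditions: DDQ (1.05 equiv), LiClO4, 2,6-dichloropyridine, 4 Å MS, DCE, 0 °C to rt; then (R)-α,α-diphenylprolinol TMS ether (20 mol %), −20 °C; then NaBH4, MeOH, −20 to 0 °C
Reagents that add atoms: none
Why: DDQ should abstract hydride from the only benzylic CH2, activated by the para oxygen of the planar benzodioxole and by the ether oxygen, to give the quinoid O-aryl oxocarbenium ion 9, and the amine then converts the aldehyde into an E-enamine whose C2 attacks C3; this is the intramolecular form of the DDQ-mediated oxidative coupling of benzylic ethers with aldehydes under enamine catalysis, and it is closely related to DDQ-induced oxocarbenium cyclisations onto tethered enol derivatives and to enamine 1,6-additions to para-quinone methides. The dioxane ring closes by a 6-(enolexo)-endo-trig attack on the C=O+ unit, which is exo with respect to the quinoid C=C(aryl) bond. C2 is set by the catalyst, whose diphenyl(silyloxy)methyl group shields one face of the enamine so that C3 adds to the face giving the (2S)-aldehyde 10, which becomes (2R) in alcohol 11 by a priority change only. C3 is set relative to C2 in a half-chair transition state with the aryl group of the cation and the enamine CH=N unit both pseudo-equatorial, which should give the trans ring. The step needs site-selective oxidation, secured by the single electron-rich benzylic CH2 and by consuming DDQ before the amine is added (which also spares the enamine and the product C3–H), and it needs the labile alpha-aryloxy aldehyde to survive, secured by borohydride reduction in the same flask at low temperature before epimerisation or beta-elimination of the aryloxide can set in.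

Step 8
Reactants: 11 methyl (E)-3-[(2R,3R)-2-(hydroxymethyl)-8-methoxy-3-(7-methoxy-2,2-dimethyl-1,3-benzodioxol-5-yl)-2,3-dihydro-1,4-benzodioxin-6-yl]prop-2-enoate
Product: 12 (E)-3-[(2R,3R)-2-(hydroxymethyl)-8-methoxy-3-(7-methoxy-2,2-dimethyl-1,3-benzodioxol-5-yl)-2,3-dihydro-1,4-benzodioxin-6-yl]prop-2-en-1-ol
Conditions: DIBAL-H (3.5 equiv), CH2Cl2, −78 to 0 °C; aq. Rochelle salt
Reagents that add atoms: none
Why: DIBAL-H 1,2-reduction of the conjugated ester should give the E-allylic alcohol without touching the ketal or the two stereocentres.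

Step 9
Reactants: 12 (E)-3-[(2R,3R)-2-(hydroxymethyl)-8-methoxy-3-(7-methoxy-2,2-dimethyl-1,3-benzodioxol-5-yl)-2,3-dihydro-1,4-benzodioxin-6-yl]prop-2-en-1-ol
Product: 13 (E)-3-[(2R,3R)-2-(hydroxymethyl)-8-methoxy-3-(7-methoxy-2,2-dimethyl-1,3-benzodioxol-5-yl)-2,3-dihydro-1,4-benzodioxin-6-yl]prop-2-enal
Conditions: activated MnO2 (excess), CH2Cl2, rt
Reagents that add atoms: none
Why: MnO2 oxidises the cinnamyl alcohol chemoselectively and should leave the saturated primary alcohol alone, while the still-masked catechol cannot be oxidised to a quinone.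

Step 10
Reactants: 13 (E)-3-[(2R,3R)-2-(hydroxymethyl)-8-methoxy-3-(7-methoxy-2,2-dimethyl-1,3-benzodioxol-5-yl)-2,3-dihydro-1,4-benzodioxin-6-yl]prop-2-enal
Product: 14 (E)-3-[(2R,3R)-3-(3,4-dihydroxy-5-methoxyphenyl)-2-(hydroxymethyl)-8-methoxy-2,3-dihydro-1,4-benzodioxin-6-yl]prop-2-enal (CNP0103768.1)
Conditions: TFA/H2O/CH2Cl2, 0 °C to rt
Reagents that add atoms: none
Why: Acid hydrolysis of the catechol isopropylidene ketal should release the two phenols and acetone, and because the trans ring is the thermodynamic isomer and C2 is not epimerisable, any acid-induced ionisation at benzylic C3 should not erode the configuration.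

**Compound list**

1 | methyl 3,4-dihydroxy-5-methoxybenzoate | COC(=O)c1cc(O)c(O)c(OC)c1 | starting material
2 | methyl 7-methoxy-2,2-dimethyl-1,3-benzodioxole-5-carboxylate | COC(=O)c1cc(OC)c2OC(C)(C)Oc2c1 | intermediate
3 | (7-methoxy-2,2-dimethyl-1,3-benzodioxol-5-yl)methanol | OCc1cc(OC)c2OC(C)(C)Oc2c1 | intermediate
4 | 3,4-dihydroxy-5-methoxybenzaldehyde (5-hydroxyvanillin) | COc1cc(C=O)cc(O)c1O | starting material
5 | 2-(4-formyl-2-hydroxy-6-methoxyphenoxy)-N-methoxy-N-methylacetamide | CON(C)C(=O)COc1c(O)cc(C=O)cc1OC | intermediate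
6 | 2-[4-formyl-2-methoxy-6-[(7-methoxy-2,2-dimethyl-1,3-benzodioxol-5-yl)methoxy]phenoxy]-N-methoxy-N-methylacetamide | CON(C)C(=O)COc1c(OC)cc(C=O)cc1OCc1cc(OC)c2OC(C)(C)Oc2c1 | intermediate
7 | methyl (E)-3-[3-methoxy-4-[2-[methoxy(methyl)amino]-2-oxoethoxy]-5-[(7-methoxy-2,2-dimethyl-1,3-benzodioxol-5-yl)methoxy]phenyl]prop-2-enoate | CON(C)C(=O)COc1c(OC)cc(/C=C/C(=O)OC)cc1OCc1cc(OC)c2OC(C)(C)Oc2c1 | intermediate
8 | methyl (E)-3-[3-methoxy-5-[(7-methoxy-2,2-dimethyl-1,3-benzodioxol-5-yl)methoxy]-4-(2-oxoethoxy)phenyl]prop-2-enoate | O=CCOc1c(OC)cc(/C=C/C(=O)OC)cc1OCc1cc(OC)c2OC(C)(C)Oc2c1 | intermediate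
9 | O-aryl oxocarbenium ion from hydride abstraction at the benzylic CH2 of 8 (cation, not isolated) | O=CCOc1c(OC)cc(/C=C/C(=O)OC)cc1[O+]=Cc1cc(OC)c2OC(C)(C)Oc2c1 | intermediate
10 | methyl (E)-3-[(2S,3R)-2-formyl-8-methoxy-3-(7-methoxy-2,2-dimethyl-1,3-benzodioxol-5-yl)-2,3-dihydro-1,4-benzodioxin-6-yl]prop-2-enoate (trans, not isolated) | COc1cc([C@H]2Oc3cc(/C=C/C(=O)OC)cc(OC)c3O[C@@H]2C=O)cc2OC(C)(C)Oc12 | intermediate
11 | methyl (E)-3-[(2R,3R)-2-(hydroxymethyl)-8-methoxy-3-(7-methoxy-2,2-dimethyl-1,3-benzodioxol-5-yl)-2,3-dihydro-1,4-benzodioxin-6-yl]prop-2-enoate | COc1cc([C@H]2Oc3cc(/C=C/C(=O)OC)cc(OC)c3O[C@@H]2CO)cc2OC(C)(C)Oc12 | intermediate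
12 | (E)-3-[(2R,3R)-2-(hydroxymethyl)-8-methoxy-3-(7-methoxy-2,2-dimethyl-1,3-benzodioxol-5-yl)-2,3-dihydro-1,4-benzodioxin-6-yl]prop-2-en-1-ol | COc1cc([C@H]2Oc3cc(/C=C/CO)cc(OC)c3O[C@@H]2CO)cc2OC(C)(C)Oc12 | intermediate
13 | (E)-3-[(2R,3R)-2-(hydroxymethyl)-8-methoxy-3-(7-methoxy-2,2-dimethyl-1,3-benzodioxol-5-yl)-2,3-dihydro-1,4-benzodioxin-6-yl]prop-2-enal | COc1cc([C@H]2Oc3cc(/C=C/C=O)cc(OC)c3O[C@@H]2CO)cc2OC(C)(C)Oc12 | intermediate
14 | (E)-3-[(2R,3R)-3-(3,4-dihydroxy-5-methoxyphenyl)-2-(hydroxymethyl)-8-methoxy-2,3-dihydro-1,4-benzodioxin-6-yl]prop-2-enal | COc1cc([C@H]2Oc3cc(/C=C/C=O)cc(OC)c3O[C@@H]2CO)cc(O)c1O | target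

**Step count and risks**

Total step count: 10. Longest linear sequence: 9 steps (1 → 2 → 3 → 6 → 7 → 8 → 11 → 12 → 13 → 14, i.e. steps 1, 2, 4–10).

Steps most likely to fail:

Step 7. Hydride abstraction from the benzyl aryl ether may be slow or the cation may collapse before it is trapped. Residual DDQ may oxidise the amine or the enamine. A racemic background closure through the free enol may erode the enantiomeric purity, and facial control at C3 may be incomplete, giving some cis ring. The fallback separates activation from stereocontrol. Setting out from aldehyde 8, acetylation (Ac2O, Et3N, DMAP, CH2Cl2) should give the enol acetate F1. Its DDQ-mediated oxidative cyclisation (DDQ, LiClO4, 2,6-dichloropyridine, DCE) onto the oxocarbenium ion should give the racemic trans aldehyde, that is 10 together with ent-10 F2. Reduction in the same flask (NaBH4, MeOH) should give 11 together with ent-11 F3. Separation on a chiral stationary phase (preparative SFC) comes back to the route at 11.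

Step 10. The acid needed to cleave the catechol ketal may promote conjugate addition of the liberated electron-rich ring to the protonated enal (oligomerisation), or the cleavage may stay incomplete. The fallback moves the acid step to a stage without an enal and ends with fluoride. Setting out from 11, aqueous TFA should give the catechol ester F4. Silylation of both phenols and the primary alcohol (TBSCl, imidazole, DMF) should give the tris-TBS ester F5. DIBAL-H (CH2Cl2, −78 °C) should give the tris-TBS allylic alcohol F6, and MnO2 the tris-TBS enal F7. Desilylation with HF·pyridine in THF comes back to the route at 14.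

Step 3. Alkylation may occur at the wrong phenol or twice, or the free ortho-phenol may lactonise onto the Weinreb amide. The fallback removes the regiochemical choice. Setting out from benzyl alcohol 3 and commercial 5-iodovanillin F8, the single phenol of F8 is alkylated with the same chloroacetamide (K2CO3, NaI, DMF) to give the iodo ether F9. A copper-catalysed Ullmann-type C–O coupling of F9 with 3 (CuI, 3,4,7,8-tetramethyl-1,10-phenanthroline, Cs2CO3, toluene, 90 °C) comes back to the route at 6 and replaces steps 3 and 4.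

**Further compounds**

F1 | step 7 | methyl (E)-3-[4-[(Z)-2-acetoxyethenoxy]-3-methoxy-5-[(7-methoxy-2,2-dimethyl-1,3-benzodioxol-5-yl)methoxy]phenyl]prop-2-enoate (enol acetate, Z drawn, E/Z mixture usable) | CC(=O)O/C=C\Oc1c(OC)cc(/C=C/C(=O)OC)cc1OCc1cc(OC)c2OC(C)(C)Oc2c1
F2 | step 7 | ent-10, methyl (E)-3-[(2R,3S)-2-formyl-8-methoxy-3-(7-methoxy-2,2-dimethyl-1,3-benzodioxol-5-yl)-2,3-dihydro-1,4-benzodioxin-6-yl]prop-2-enoate | COc1cc([C@@H]2Oc3cc(/C=C/C(=O)OC)cc(OC)c3O[C@H]2C=O)cc2OC(C)(C)Oc12
F3 | step 7 | ent-11, methyl (E)-3-[(2S,3S)-2-(hydroxymethyl)-8-methoxy-3-(7-methoxy-2,2-dimethyl-1,3-benzodioxol-5-yl)-2,3-dihydro-1,4-benzodioxin-6-yl]prop-2-enoate | COc1cc([C@@H]2Oc3cc(/C=C/C(=O)OC)cc(OC)c3O[C@H]2CO)cc2OC(C)(C)Oc12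
F4 | step 10 | methyl (E)-3-[(2R,3R)-3-(3,4-dihydroxy-5-methoxyphenyl)-2-(hydroxymethyl)-8-methoxy-2,3-dihydro-1,4-benzodioxin-6-yl]prop-2-enoate | COc1cc([C@H]2Oc3cc(/C=C/C(=O)OC)cc(OC)c3O[C@@H]2CO)cc(O)c1O
F5 | step 10 | methyl (E)-3-[(2R,3R)-3-[3,4-bis(tert-butyldimethylsilyloxy)-5-methoxyphenyl]-2-[(tert-butyldimethylsilyloxy)methyl]-8-methoxy-2,3-dihydro-1,4-benzodioxin-6-yl]prop-2-enoate | COc1cc([C@H]2Oc3cc(/C=C/C(=O)OC)cc(OC)c3O[C@@H]2CO[Si](C)(C)C(C)(C)C)cc(O[Si](C)(C)C(C)(C)C)c1O[Si](C)(C)C(C)(C)C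
F6 | step 10 | (E)-3-[(2R,3R)-3-[3,4-bis(tert-butyldimethylsilyloxy)-5-methoxyphenyl]-2-[(tert-butyldimethylsilyloxy)methyl]-8-methoxy-2,3-dihydro-1,4-benzodioxin-6-yl]prop-2-en-1-ol | COc1cc([C@H]2Oc3cc(/C=C/CO)cc(OC)c3O[C@@H]2CO[Si](C)(C)C(C)(C)C)cc(O[Si](C)(C)C(C)(C)C)c1O[Si](C)(C)C(C)(C)C
F7 | step 10 | (E)-3-[(2R,3R)-3-[3,4-bis(tert-butyldimethylsilyloxy)-5-methoxyphenyl]-2-[(tert-butyldimethylsilyloxy)methyl]-8-methoxy-2,3-dihydro-1,4-benzodioxin-6-yl]prop-2-enal | COc1cc([C@H]2Oc3cc(/C=C/C=O)cc(OC)c3O[C@@H]2CO[Si](C)(C)C(C)(C)C)cc(O[Si](C)(C)C(C)(C)C)c1O[Si](C)(C)C(C)(C)C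
F8 | step 3 | 4-hydroxy-3-iodo-5-methoxybenzaldehyde (5-iodovanillin, commercial) | COc1cc(C=O)cc(I)c1O
F9 | step 3 | 2-(4-formyl-2-iodo-6-methoxyphenoxy)-N-methoxy-N-methylacetamide | CON(C)C(=O)COc1c(I)cc(C=O)cc1OC
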